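**Retrosynthetic overview**
- Last bond: benzoylation of the single free secondary hydroxyl of a cis tertiary/secondary diol; the tertiary hydroxyl is never protected.
- Key disconnection: the trans C1–OH / C2–OAc pair comes from allylic acetolysis of a C1–C2 vinyl oxirane, made by hydroxyl-directed epoxidation of a trans-5,6-dioxygenated cyclohexa-1,3-diene; both events run in one flask, as in the presumed arene oxide → trans-dihydrodiol → epoxide → tetrol biogenesis.
- The diene comes from Stille acetoxymethylation of a bromodiene trans hydroxy benzoate.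
- The trans relationship comes from Mitsunobu inversion of the cis-dihydrodiol of bromobenzene.
- Ring order: the carbocycle is carried unchanged from the enzymatically dearomatised benzene ring; the oxirane is the only ring formed (step 4) and is opened in the same step.

Assumption: (1S,2S)-3-bromocyclohexa-3,5-diene-1,2-diol (the microbial dihydroxylation product of bromobenzene) and (tributylstannyl)methanol are taken as purchasable.

Locants in the "Why" lines use target numbering: C1 = C(OH)CH2OAc, C2 = CHOAc, C3=C4, C5 and C6 = CHOBz (C6 next to C1).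

**Step 1**
Reactants: 1 (1S,2S)-3-bromocyclohexa-3,5-diene-1,2-diol
Product: 2 (1R,6S)-5-bromo-6-hydroxycyclohexa-2,4-dien-1-yl benzoate (benzoate trans to the free hydroxyl)
Conditions: PhCO2H, PPh3, DIAD, THF, −30 → 0 °C
Reagents that add atoms: benzoic acid, O=C(O)c1ccccc1
Why: Mitsunobu reaction; the less hindered allylic hydroxyl remote from bromine (future C5) forms the oxyphosphonium and is displaced by benzoate with SN2 inversion, which turns the cis-diol into the trans hydroxy benzoate, while the future C6 carbinol is untouched and the low temperature holds back dehydration to 2-bromophenol.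

**Step 2**
Reactants: 3 (tributylstannyl)methanol
Product: 4 (tributylstannyl)methyl acetate
Conditions: Ac2O, Et3N, DMAP (cat.), CH2Cl2, 0 °C → rt
Reagents that add atoms: acetic anhydride, CC(=O)OC(C)=O
Why: DMAP-catalysed O-acetylation of a primary alcohol; no stereocentre is involved.

**Step 3**
Reactants: 2 (1R,6S)-5-bromo-6-hydroxycyclohexa-2,4-dien-1-yl benzoate; 4 (tributylstannyl)methyl acetate
Product: 5 (1R,6R)-5-(acetoxymethyl)-6-hydroxycyclohexa-2,4-dien-1-yl benzoate
Conditions: Pd(PPh3)4 (5 mol%), CuI (10 mol%), 1,4-dioxane, 70 °C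
Reagents that add atoms: (tributylstannyl)methyl acetate 4, CCCC[Sn](CCCC)(CCCC)COC(C)=O
Why: Migita–Kosugi–Stille coupling; oxidative addition of the zerovalent palladium complex Pd(PPh3)4 into the dienyl C–Br bond is faster than ionisation of the allylic benzoate, the α-oxygenated CH2OAc group transfers from tin in preference to butyl, and no stereocentre is touched.

**Step 4**
Reactants: 5 (1R,6R)-5-(acetoxymethyl)-6-hydroxycyclohexa-2,4-dien-1-yl benzoate
Product: 7 (1R,4S,5S,6S)-4-acetoxy-5-(acetoxymethyl)-5,6-dihydroxycyclohex-2-en-1-yl benzoate, via vinyl epoxide 6 (not isolated)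
Conditions: VO(acac)2 (5 mol%), t-BuOOH (decane), CH2Cl2, 0 °C; then CsOAc, AcOH, 40 °C
Reagents that add atoms: tert-butyl hydroperoxide, CC(C)(C)OO; acetic acid, CC(=O)O
Why: Vanadium-catalysed hydroxyl-directed epoxidation (Sharpless–Michaelson type) delivers oxygen to the trisubstituted C1=C2 alkene on the face of the C6 hydroxyl and so sets C1; acetate then opens the vinyl oxirane at the allylic carbon C2 by SN2 with inversion and so sets C2 trans to the C1 oxygen, the same epoxide formation and allylic opening that links the pipoxide-type epoxides to the zeylenol-type tetrols.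

**Step 5**
Reactants: 7 (1R,4S,5S,6S)-4-acetoxy-5-(acetoxymethyl)-5,6-dihydroxycyclohex-2-en-1-yl benzoate
Product: 8 [(1R,2S,5R,6S)-2-acetoxy-5,6-bis(benzoyloxy)-1-hydroxycyclohex-3-en-1-yl]methyl acetate
Conditions: BzCl, pyridine, DMAP (cat.), CH2Cl2, 0 °C → rt
Reagents that add atoms: benzoyl chloride, O=C(Cl)c1ccccc1
Why: DMAP-catalysed acylation (Steglich-type acyl transfer) benzoylates only the secondary C6 hydroxyl because the tertiary C1 hydroxyl is inert under these conditions; any benzoyl shift between O5 and O6 converges on the same dibenzoate and no stereocentre changes.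

**Compound list**
1 | (1S,2S)-3-bromocyclohexa-3,5-diene-1,2-diol (cis-diol) | BrC1=CC=C[C@H](O)[C@@H]1O | starting material
2 | (1R,6S)-5-bromo-6-hydroxycyclohexa-2,4-dien-1-yl benzoate (trans) | BrC1=CC=C[C@@H](OC(=O)c2ccccc2)[C@@H]1O | intermediate
3 | (tributylstannyl)methanol | CCCC[Sn](CCCC)(CCCC)CO | starting material
4 | (tributylstannyl)methyl acetate | CCCC[Sn](CCCC)(CCCC)COC(C)=O | intermediate
5 | (1R,6R)-5-(acetoxymethyl)-6-hydroxycyclohexa-2,4-dien-1-yl benzoate (trans) | CC(=O)OCC1=CC=C[C@@H](OC(=O)c2ccccc2)[C@@H]1O | intermediate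
6 | [(1S,2S,3R,6R)-3-(benzoyloxy)-2-hydroxy-7-oxabicyclo[4.1.0]hept-4-en-1-yl]methyl acetate (vinyl epoxide, oxirane cis to the free hydroxyl, formed in the flask) | CC(=O)OC[C@@]12O[C@@H]1C=C[C@@H](OC(=O)c3ccccc3)[C@@H]2O | intermediate
7 | (1R,4S,5S,6S)-4-acetoxy-5-(acetoxymethyl)-5,6-dihydroxycyclohex-2-en-1-yl benzoate | CC(=O)OC[C@@]1(O)[C@@H](OC(C)=O)C=C[C@@H](OC(=O)c2ccccc2)[C@@H]1O | intermediate
8 | [(1R,2S,5R,6S)-2-acetoxy-5,6-bis(benzoyloxy)-1-hydroxycyclohex-3-en-1-yl]methyl acetate | CC(=O)OC[C@@]1(O)[C@@H](OC(C)=O)C=C[C@@H](OC(=O)c2ccccc2)[C@@H]1OC(=O)c1ccccc1 | target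

**Totals**
Total step count: 5. Longest linear sequence: 4 steps (1 → 2 → 5 → 7 → 8); the stannane branch adds 1 step.

**Steps most likely to fail, with fallbacks**

Step 1 (Mitsunobu on a free diene-diol; risk of dehydration to 2-bromophenol or attack at the wrong hydroxyl). The fallback sets out from 1 and comes back at 6. The inversion is postponed until the diene is consumed. Stille coupling of 1 with 4 (Pd(PPh3)4, CuI, dioxane) gives the cis-diol [(5S,6R)-5,6-dihydroxycyclohexa-1,3-dien-1-yl]methyl acetate F1. VO(acac)2/t-BuOOH epoxidises its trisubstituted alkene on the face of both hydroxyls to give [(1S,2S,3S,6R)-2,3-dihydroxy-7-oxabicyclo[4.1.0]hept-4-en-1-yl]methyl acetate F2. Mitsunobu benzoylation (PhCO2H, PPh3, DIAD) at the less hindered allylic hydroxyl, with no diene left to aromatise, gives 6, which is isolated here and taken on with CsOAc/AcOH to 7.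

Step 3 (slow transfer of the sp3 group from 4, or palladium ionising the allylic benzoate). The fallback sets out from 2 and comes back at 5. Compound 2 is coupled with the parent stannane 3, whose hydroxymethyl transfer is well established, to give (1R,6R)-6-hydroxy-5-(hydroxymethyl)cyclohexa-2,4-dien-1-yl benzoate F3. Only the primary allylic hydroxyl is then acetylated (AcCl, 2,4,6-collidine, CH2Cl2, −78 °C) to reach 5.

Step 4 (wrong epoxide face, 1,4-opening at C4, or participation by the CH2OAc group). The fallback sets out from 5 and comes back at 8. It uses the opposite oxirane face and an internal nucleophile: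
- Benzoylation of 5 (BzCl, pyridine) gives (1R,2R)-3-(acetoxymethyl)cyclohexa-3,5-diene-1,2-diyl dibenzoate F4.
- mCPBA adds anti to the C6 benzoate to give [(1S,2S,3R,6S)-2,3-bis(benzoyloxy)-7-oxabicyclo[4.1.0]hept-4-en-1-yl]methyl acetate F5.
- Catalytic BF3·OEt2 (CH2Cl2, −78 °C, then aqueous NaHCO3) lets the C6 benzoate carbonyl open the oxirane at tertiary C1 from the rear. Hydrolysis of the bridged benzoxonium returns the benzoyl to O6 and gives [(1R,2S,5R,6S)-5,6-bis(benzoyloxy)-1,2-dihydroxycyclohex-3-en-1-yl]methyl acetate F6, with C1 inverted and the C2 oxygen retained.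
- Ac2O/pyridine acetylates the C2 hydroxyl to give 8.

**Further compounds**
F1 | step 1 | [(5S,6R)-5,6-dihydroxycyclohexa-1,3-dien-1-yl]methyl acetate | CC(=O)OCC1=CC=C[C@H](O)[C@@H]1O
F2 | step 1 | [(1S,2S,3S,6R)-2,3-dihydroxy-7-oxabicyclo[4.1.0]hept-4-en-1-yl]methyl acetate | CC(=O)OC[C@@]12O[C@@H]1C=C[C@H](O)[C@@H]2O
F3 | step 3 | (1R,6R)-6-hydroxy-5-(hydroxymethyl)cyclohexa-2,4-dien-1-yl benzoate | OCC1=CC=C[C@@H](OC(=O)c2ccccc2)[C@@H]1O
F4 | step 4 | (1R,2R)-3-(acetoxymethyl)cyclohexa-3,5-diene-1,2-diyl dibenzoate | CC(=O)OCC1=CC=C[C@@H](OC(=O)c2ccccc2)[C@@H]1OC(=O)c1ccccc1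
F5 | step 4 | [(1S,2S,3R,6S)-2,3-bis(benzoyloxy)-7-oxabicyclo[4.1.0]hept-4-en-1-yl]methyl acetate | CC(=O)OC[C@]12O[C@H]1C=C[C@@H](OC(=O)c3ccccc3)[C@@H]2OC(=O)c1ccccc1
F6 | step 4 | [(1R,2S,5R,6S)-5,6-bis(benzoyloxy)-1,2-dihydroxycyclohex-3-en-1-yl]methyl acetate | CC(=O)OC[C@@]1(O)[C@@H](O)C=C[C@@H](OC(=O)c2ccccc2)[C@@H]1OC(=O)c1ccccc1
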